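**Retrosynthetic overview**
1. Target 17 ⇐ heptaacetate 16 by lipase-catalysed alcoholysis, a neutral final unmasking of all seven phenols.
2. 16 ⇐ Mizoroki–Heck coupling of aryl bromide pentaacetate 12 with 3,5-diacetoxystyrene 15, which builds the E-stilbene.
3. 12 ⇐ trans-dihydrobenzofuran 10 (BBr3, then Ac2O) ⇐ cis-dihydrobenzofuran 9 by acid epimerization at C2.
4. 9 ⇐ enantioselective Rh(II)-carbene 1,5-C–H insertion of diazo compound 8 (from hydrazone 7). This closes the dihydrofuran ring, the only ring made; all benzene rings are bought.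
5. Ketone 6 ⇐ Friedel–Crafts acylation of 1 with 2, ortho-demethylation, O-benzylation with 5.

Assumption: Rh2(S-PTAD)4 is written as the antipode that delivers (2R,3S)-9; if the sense of induction proves opposite, the commercial R-antipode is used and nothing else changes.

**Route**

Step 1
Reactants: 1 1-bromo-2,4-dimethoxybenzene; 2 3,5-dimethoxybenzoyl chloride
Product: 3 (5-bromo-2,4-dimethoxyphenyl)(3,5-dimethoxyphenyl)methanone
Conditions: AlCl3 (1.2 equiv), CH2Cl2, 0 °C → rt
Reagents that add atoms: none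
Why: Friedel–Crafts acylation goes at the unhindered position of 1 that is para to one methoxy and ortho to the other, so the bromine is fixed para to the methoxy cleaved in step 2.

Step 2
Reactants: 3 (5-bromo-2,4-dimethoxyphenyl)(3,5-dimethoxyphenyl)methanone
Product: 4 (5-bromo-2-hydroxy-4-methoxyphenyl)(3,5-dimethoxyphenyl)methanone
Conditions: BCl3 (1.5 equiv), CH2Cl2, −78 → 0 °C; H2O quench
Reagents that add atoms: none
Why: Chelation-controlled Lewis-acid ether cleavage removes only the methoxy ortho to the ketone carbonyl, leaving the other three methoxy groups and the aryl bromide intact.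

Step 3
Reactants: 4 (5-bromo-2-hydroxy-4-methoxyphenyl)(3,5-dimethoxyphenyl)methanone; 5 4-(chloromethyl)-1,2-dimethoxybenzene
Product: 6 {5-bromo-2-[(3,4-dimethoxyphenyl)methoxy]-4-methoxyphenyl}(3,5-dimethoxyphenyl)methanone
Conditions: K2CO3 (2 equiv), DMF, 60 °C
Reagents that add atoms: none
Why: Williamson etherification of the phenol with the reactive electron-rich benzylic chloride installs the OCH2Ar unit whose CH2 becomes C2.

Step 4
Reactants: 6 {5-bromo-2-[(3,4-dimethoxyphenyl)methoxy]-4-methoxyphenyl}(3,5-dimethoxyphenyl)methanone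
Product: 7 hydrazone of ketone 6 (E/Z mixture)
Conditions: N2H4·H2O (10 equiv), AcOH (cat.), EtOH, 80 °C, sealed tube
Reagents that add atoms: hydrazine (as monohydrate), NN
Why: Hydrazone condensation of the diaryl ketone; excess hydrazine suppresses azine formation and both C=N isomers give the same diazo compound.

Step 5
Reactants: 7 hydrazone of ketone 6
Product: 9 (2R,3S)-5-bromo-2-(3,4-dimethoxyphenyl)-3-(3,5-dimethoxyphenyl)-6-methoxy-2,3-dihydro-1-benzofuran (2,3-cis), via diaryldiazomethane 8 (not isolated)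
Conditions: MnO2 (8 equiv), CH2Cl2, 0 °C, filter through Celite; then Rh2(S-PTAD)4 (1 mol %), CH2Cl2, −20 °C → rt
Reagents that add atoms: none
Why: Dehydrogenation gives the donor/donor diazo compound, whose chiral Rh(II) carbene undergoes intramolecular 1,5-C–H insertion into the activated benzylic ether C–H; this asymmetric catalysis sets C3 (S) and C2 together as the 2,3-cis isomer.

Step 6
Reactants: 9 (2R,3S)-cis-dihydrobenzofuran
Product: 10 (2S,3S)-5-bromo-2-(3,4-dimethoxyphenyl)-3-(3,5-dimethoxyphenyl)-6-methoxy-2,3-dihydro-1-benzofuran (2,3-trans)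
Conditions: TFA (10 equiv), CH2Cl2 (0.02 M), 0 °C → rt
Reagents that add atoms: none
Why: Acid-catalysed epimerization by reversible ionization of the C2–O bond to the 3,4-dimethoxybenzylic cation and reclosure gives the thermodynamically favoured trans isomer, inverting C2 (R → S) while C3 (S) is not part of the ionizing bond and stays.

Step 7
Reactants: 10 (2S,3S)-trans-dihydrobenzofuran pentamethyl ether
Product: 11 4-[(2S,3S)-5-bromo-3-(3,5-dihydroxyphenyl)-6-hydroxy-2,3-dihydro-1-benzofuran-2-yl]benzene-1,2-diol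
Conditions: BBr3 (12 equiv), CH2Cl2, −78 °C → rt; H2O quench; crude used directly
Reagents that add atoms: none
Why: Lewis-acid demethylation cleaves all five aryl methyl ethers; any reversible C2–O opening returns the trans isomer already in hand and the aryl bromide is inert.

Step 8
Reactants: 11 trans-pentaphenol
Product: 12 pentaacetate of 11, (2S,3S)
Conditions: Ac2O (10 equiv), pyridine, DMAP (cat.), 0 °C → rt
Reagents that add atoms: acetic anhydride, CC(=O)OC(C)=O
Why: DMAP-catalysed O-acetylation caps the air-sensitive pentaphenol as a stable, purifiable pentaacetate that tolerates the Heck reaction.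

Step 9
Reactants: 13 3,5-dihydroxybenzaldehyde
Product: 14 5-ethenylbenzene-1,3-diol
Conditions: Ph3PCH3Br (3.5 equiv), KOtBu (3.4 equiv), THF, 0 °C → rt; aq. NH4Cl; used crude
Reagents that add atoms: methyltriphenylphosphonium bromide, C[P+](c1ccccc1)(c1ccccc1)c1ccccc1.[Br-]
Why: Wittig methylenation; the two meta-phenoxides formed by the extra base are not conjugated with the aldehyde and do not block olefination.

Step 10
Reactants: 14 5-ethenylbenzene-1,3-diol
Product: 15 5-ethenyl-1,3-phenylene diacetate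
Conditions: Ac2O (3 equiv), pyridine, DMAP (cat.), CH2Cl2, 0 °C → rt
Reagents that add atoms: acetic anhydride, CC(=O)OC(C)=O
Why: O-acetylation gives a storable styrene that carries the same ester protection as the core.

Step 11
Reactants: 12 pentaacetate aryl bromide; 15 5-ethenyl-1,3-phenylene diacetate
Product: 16 heptaacetate of the target, (2S,3S), E
Conditions: Pd2(dba)3 (2.5 mol %), [HP(t-Bu)3]BF4 (10 mol %), Cy2NMe (1.5 equiv), 1,4-dioxane, 80 °C
Reagents that add atoms: none
Why: Mizoroki–Heck coupling; the bulky electron-rich phosphine activates the electron-rich ortho-substituted aryl bromide, syn-insertion/β-hydride elimination gives the E-stilbene, and the anhydrous hindered amine leaves the aryl acetates intact.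

Step 12
Reactants: 16 heptaacetate
Product: 17 5-[(E)-2-[(2S,3S)-2-(3,4-dihydroxyphenyl)-3-(3,5-dihydroxyphenyl)-6-hydroxy-2,3-dihydro-1-benzofuran-5-yl]ethenyl]benzene-1,3-diol
Conditions: lipase (immobilized Candida antarctica lipase B, Novozym 435), n-BuOH (30 equiv), MTBE/THF 3:1, 45 °C, Ar, dark
Reagents that add atoms: none
Why: Lipase-catalysed transesterification (alcoholysis) moves all seven phenolic acetyl groups to n-butanol under neutral, non-aqueous conditions, so the 4-hydroxybenzylic C2–O bond (both stereocenters), the catechol and the E-stilbene are not touched.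

**Compound list**
1 | 1-bromo-2,4-dimethoxybenzene | COc1ccc(Br)c(OC)c1 | starting material
2 | 3,5-dimethoxybenzoyl chloride | COc1cc(OC)cc(C(Cl)=O)c1 | starting material
3 | (5-bromo-2,4-dimethoxyphenyl)(3,5-dimethoxyphenyl)methanone | COc1cc(OC)c(C(=O)c2cc(OC)cc(OC)c2)cc1Br | intermediate
4 | (5-bromo-2-hydroxy-4-methoxyphenyl)(3,5-dimethoxyphenyl)methanone | COc1cc(O)c(C(=O)c2cc(OC)cc(OC)c2)cc1Br | intermediate
5 | 4-(chloromethyl)-1,2-dimethoxybenzene (3,4-dimethoxybenzyl chloride) | COc1ccc(CCl)cc1OC | starting material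
6 | {5-bromo-2-[(3,4-dimethoxyphenyl)methoxy]-4-methoxyphenyl}(3,5-dimethoxyphenyl)methanone | COc1cc(OCc2ccc(OC)c(OC)c2)c(C(=O)c2cc(OC)cc(OC)c2)cc1Br | intermediate
7 | hydrazone of 6 (E/Z mixture) | COc1cc(OCc2ccc(OC)c(OC)c2)c(C(=NN)c2cc(OC)cc(OC)c2)cc1Br | intermediate
8 | diaryldiazomethane from 7 | COc1cc(OCc2ccc(OC)c(OC)c2)c(C(=[N+]=[N-])c2cc(OC)cc(OC)c2)cc1Br | intermediate (not isolated)
9 | (2R,3S)-5-bromo-2-(3,4-dimethoxyphenyl)-3-(3,5-dimethoxyphenyl)-6-methoxy-2,3-dihydro-1-benzofuran (cis) | Brc1cc2c(cc1OC)O[C@@H](c1ccc(OC)c(OC)c1)[C@H]2c1cc(OC)cc(OC)c1 | intermediate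
10 | (2S,3S)-5-bromo-2-(3,4-dimethoxyphenyl)-3-(3,5-dimethoxyphenyl)-6-methoxy-2,3-dihydro-1-benzofuran (trans) | Brc1cc2c(cc1OC)O[C@H](c1ccc(OC)c(OC)c1)[C@H]2c1cc(OC)cc(OC)c1 | intermediate
11 | 4-[(2S,3S)-5-bromo-3-(3,5-dihydroxyphenyl)-6-hydroxy-2,3-dihydro-1-benzofuran-2-yl]benzene-1,2-diol | Brc1cc2c(cc1O)O[C@H](c1ccc(O)c(O)c1)[C@H]2c1cc(O)cc(O)c1 | intermediate
12 | pentaacetate of 11, (2S,3S) | Brc1cc2c(cc1OC(C)=O)O[C@H](c1ccc(OC(C)=O)c(OC(C)=O)c1)[C@H]2c1cc(OC(C)=O)cc(OC(C)=O)c1 | intermediate
13 | 3,5-dihydroxybenzaldehyde | O=Cc1cc(O)cc(O)c1 | starting material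
14 | 5-ethenylbenzene-1,3-diol (3,5-dihydroxystyrene) | C=Cc1cc(O)cc(O)c1 | intermediate
15 | 5-ethenyl-1,3-phenylene diacetate (3,5-diacetoxystyrene) | C=Cc1cc(OC(C)=O)cc(OC(C)=O)c1 | intermediate
16 | heptaacetate of the target, (2S,3S), E | CC(=O)Oc1cc(OC(C)=O)cc(/C=C/c2cc3c(cc2OC(C)=O)O[C@H](c2ccc(OC(C)=O)c(OC(C)=O)c2)[C@H]3c2cc(OC(C)=O)cc(OC(C)=O)c2)c1 | intermediate
17 | 5-[(E)-2-[(2S,3S)-2-(3,4-dihydroxyphenyl)-3-(3,5-dihydroxyphenyl)-6-hydroxy-2,3-dihydro-1-benzofuran-5-yl]ethenyl]benzene-1,3-diol | Oc1cc(O)cc(/C=C/c2cc3c(cc2O)O[C@H](c2ccc(O)c(O)c2)[C@H]3c2cc(O)cc(O)c2)c1 | target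

**Totals**
Total step count: 12. Longest linear sequence: 10 steps (steps 1–8, 11, 12); the styrene branch (steps 9–10) joins at step 11.

**Steps most likely to fail, with fallbacks**

Step 5 (asymmetric C–H insertion: ee, dr, carbene side reactions). The fallback sets out from hydrazone 7. It is oxidised as before and cyclised with achiral Rh2(esp)2 to the racemic cis-dihydrobenzofuran, that is 9 together with its mirror image (2S,3R)-5-bromo-2-(3,4-dimethoxyphenyl)-3-(3,5-dimethoxyphenyl)-6-methoxy-2,3-dihydro-1-benzofuran F1. The two are separated by preparative chiral SFC, and the route is rejoined at 9.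

Step 6 (acid epimerization: cationic by-products, or erosion at C3 through elimination and re-addition). The fallback sets out from 9 and skips the separate acid step. BBr3 in CH2Cl2 demethylates 9 directly to the cis-pentaphenol 4-[(2R,3S)-5-bromo-3-(3,5-dihydroxyphenyl)-6-hydroxy-2,3-dihydro-1-benzofuran-2-yl]benzene-1,2-diol F2. Its free 4-hydroxyl lets the C2–O bond open through a neutral p-quinone methide, and holding the mixture at rt (or warming the crude in AcOH) converges it on the trans isomer, coming back to the route at 11.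

Step 12 (exhaustive enzymatic deacetylation may stall at hindered aryl acetates). The fallback sets out from 11 and, for the styrene, from 14, and changes the ester to one that lipases accept better. Butanoic anhydride/pyridine converts 11 to the pentabutanoate of 11 F3 and 14 to 5-ethenyl-1,3-phenylene dibutanoate F4. The same Heck conditions join them to the heptabutanoate of the target F5, and the same lipase/n-BuOH alcoholysis releases the phenols, coming back to the route at 17.

**Further compounds**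
F1 | step 5 | (2S,3R)-5-bromo-2-(3,4-dimethoxyphenyl)-3-(3,5-dimethoxyphenyl)-6-methoxy-2,3-dihydro-1-benzofuran (enantiomer of 9) | Brc1cc2c(cc1OC)O[C@H](c1ccc(OC)c(OC)c1)[C@@H]2c1cc(OC)cc(OC)c1
F2 | step 6 | 4-[(2R,3S)-5-bromo-3-(3,5-dihydroxyphenyl)-6-hydroxy-2,3-dihydro-1-benzofuran-2-yl]benzene-1,2-diol (cis-pentaphenol) | Brc1cc2c(cc1O)O[C@@H](c1ccc(O)c(O)c1)[C@H]2c1cc(O)cc(O)c1
F3 | step 12 | pentabutanoate of 11, (2S,3S) | Brc1cc2c(cc1OC(=O)CCC)O[C@H](c1ccc(OC(=O)CCC)c(OC(=O)CCC)c1)[C@H]2c1cc(OC(=O)CCC)cc(OC(=O)CCC)c1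
F4 | step 12 | 5-ethenyl-1,3-phenylene dibutanoate | C=Cc1cc(OC(=O)CCC)cc(OC(=O)CCC)c1
F5 | step 12 | heptabutanoate of the target, (2S,3S), E | CCCC(=O)Oc1cc(OC(=O)CCC)cc(/C=C/c2cc3c(cc2OC(=O)CCC)O[C@H](c2ccc(OC(=O)CCC)c(OC(=O)CCC)c2)[C@H]3c2cc(OC(=O)CCC)cc(OC(=O)CCC)c2)c1
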